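The synthesis rests on opening the γ-lactone ring (O7–C7–C8–C17–C19) retrosynthetically to a (7E)-C7=C8 olefin. The key step exploits three features: O7 and the C8 hydroxyl are anti across C7–C8, the C8 hydroxyl is erythro to the C9 carbinol, and C7 is allylic to C5=C6. In one operation, C9–OH-directed vanadium epoxidation and acid-triggered 5-endo attack of the C19 ester carbonyl on C7 form both C–O bonds, close the lactone and set C7 and C8. The precursor is a fully substituted cyclopentane bearing the C2 vinyl carbinol acetate and a 9-hydroxy (5Z,7E)-dienyl iodide with a tert-butyl propionate arm on C8. The ten-membered ring is closed afterwards at C4–C5.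

Key step: step 18

**Numbering (target numbering throughout):** the ten-membered ring is C1–C10. The cyclopentane is C1, C10, C11, C13, C14. C12 is the carbon on C11 that ends as CHO, and C15 is the methyl on C1. C17, C18 and C19 are the lactone CH, its methyl and the carbonyl.

**Faces of the cyclopentane:** "up" carries O14, C2, H10 and the C11 methyl. "Down" carries C15, C9 and C12.

**Target descriptors:** 2R, 7S, 8R, 9R, 11S, 14S, 17R, 5Z.

**Design remark:** C19 is carried as the tert-butyl ester up to the key step. The free 9-hydroxy acid is a γ-hydroxy acid that would close onto O9 and remove the directing hydroxyl. The tert-butyl ester also avoids an ester hydrolysis that the acetates would not survive.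

**Assumption 1:** (S)-BINAP is taken to give (S)-4. If the sense of induction is opposite, the ligand antipode is used.

**Assumption 2:** the target is taken as the open C9-hydroxy C12-aldehyde drawn. A C9–O–C12 lactol would only be its ring-chain tautomer.

Step 1
Reactants: 1 but-2-yn-1-ol; 2 3-chloro-2-methylprop-1-ene
Product: 3 but-2-ynyl methallyl ether (1-[(2-methylprop-2-en-1-yl)oxy]but-2-yne)
Conditions: NaH, n-Bu4NI (cat.), THF, 0 °C to rt
Reagents that add atoms: none
Why: Williamson ether synthesis: the primary propargylic alkoxide displaces the allylic chloride (iodide catalysis) and no stereocentre is involved.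

Step 2
Reactants: 3 but-2-ynyl methallyl ether
Product: 4 (3aS)-3a,6-dimethyl-3,3a,4,5-tetrahydro-1H-cyclopenta[c]furan-5-one (bicyclic enone: C14=O; C1(Me)=C10; ring ether C9H2–O–C12H2; quaternary C11 S)
Conditions: [Rh(CO)2Cl]2 (3 mol %), (S)-BINAP (9 mol %), AgOTf (12 mol %), CO (1 atm), THF, 90 °C
Reagents that add atoms: carbon monoxide, [C-]#[O+]
Why: Rhodium(I)/BINAP-catalysed asymmetric intramolecular Pauson–Khand-type [2+2+1] reaction of a 1,6-enyne ether, which forms C10–C11, C13–C14 and C14–C1 at once and sets the quaternary C11 (S) through face-selective olefin insertion in the chiral rhodacycle.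

Step 3
Reactants: 4 bicyclic enone
Product: 5 cis-fused keto ether (H10 up and cis to the C11 methyl; C15 down)
Conditions: H2 (4 bar), 10 % Pd/C, EtOAc, rt
Reagents that add atoms: none
Why: Heterogeneous catalytic hydrogenation of the enone C=C: only the cis-fused bicyclo[3.3.0]octane is reachable, so H10 ends cis to the C11 methyl (up) and C9 cis to C12, while the C1 configuration is irrelevant because step 5 removes it.

Step 4
Reactants: 5 cis-fused keto ether
Product: 6 cis-fused keto lactone (C9 lactone carbonyl; O bound to C12; C14 ketone)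
Conditions: RuCl3·xH2O (5 mol %), NaIO4, EtOAc/MeCN/H2O, rt
Reagents that add atoms: sodium periodate, [Na+].[O-]I(=O)(=O)=O
Why: Ruthenium tetroxide oxidation of a cyclic ether to a lactone (catalytic RuCl3/periodate), which should take the C9 methylene next to tertiary C10 rather than the neopentyl C12 methylene next to quaternary C11, and leaves the ketone alone.

Step 5
Reactants: 6 cis-fused keto lactone
Product: 7 C14 trimethylsilyl enol ether (C1=C14 tetrasubstituted; lactone intact)
Conditions: TMSCl, NaI, Et3N, MeCN, rt
Reagents that add atoms: chlorotrimethylsilane, C[Si](C)(C)Cl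
Why: Silyl enol ether formation under equilibrating conditions (iodotrimethylsilane made in situ with amine base), which favours the tetrasubstituted C1=C14 isomer over the C13=C14 isomer and so fixes the site of the next C–C bond.

Step 6
Reactants: 7 C14 trimethylsilyl enol ether; 8 acrolein
Product: 9 aldol keto lactone (C1 quaternary with C2 up and C15 down; C2 carbinol epimers)
Conditions: BF3·OEt2, CH2Cl2, −78 °C; aq. NaHCO3
Reagents that add atoms: none
Why: Mukaiyama aldol addition (1,2 to the BF3-activated enal): the electrophile reaches C1 on the convex face of the cis-bicycle, anti to the vicinal C9 carbonyl branch, so C2 ends up and C15 down, and the carbinol configuration at C2 does not matter because steps 8 and 9 reset it.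

Step 7
Reactants: 9 aldol keto lactone
Product: 10 (14S)-diol lactone (O14 up; C2 carbinol epimers)
Conditions: (R)-Me-CBS oxazaborolidine, catecholborane, toluene, −78 to −40 °C; pH 7 buffer
Reagents that add atoms: none
Why: Corey–Bakshi–Shibata reduction: the oxazaborolidine tells quaternary C1 from the C13 methylene and delivers hydride to the lower face, the face that the branched C2 borate leaves open, giving 14S (OH up, cis to C2); catecholborane spares vinyl group and lactone, and material of the wrong enantiomeric series becomes a separable diastereomer.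

Step 8
Reactants: 10 (14S)-diol lactone
Product: 11 (14S)-hydroxy vinyl ketone lactone (C2=O)
Conditions: MnO2, CH2Cl2, rt; filtered and used crude
Reagents that add atoms: none
Why: Manganese dioxide oxidises only the allylic C2 carbinol, merging both C2 epimers into one vinyl ketone while the saturated C14 alcohol survives; the product is carried on without purification to forestall oxa-Michael closure of O14 onto C4.

Step 9
Reactants: 11 (14S)-hydroxy vinyl ketone lactone
Product: 12 (2R,14S)-syn-1,3-diol lactone
Conditions: Et2BOMe, THF/MeOH 4:1, −78 °C; NaBH4; AcOH, MeOH co-evaporation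
Reagents that add atoms: none
Why: Narasaka–Prasad reduction: the diethylboron chelate between O14 and the C2 carbonyl adopts the half-chair with C10 axial, external hydride attacks anti to C10 (syn-axial only to H14), and the syn-1,3-diol with 2R results, 1,2-selectively at low temperature.

Step 10
Reactants: 12 (2R,14S)-syn-1,3-diol lactone; 13 3,3-diethoxyprop-1-yne
Product: 15 C9 ynone triol (open form of its hemiketal; free O2H O12H O14H; C6 diethyl acetal), via lithium acetylide 14 (not isolated)
Conditions: 13, n-BuLi, THF, −78 °C; 12, −78 to −40 °C; AcOH, −78 °C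
Reagents that add atoms: none
Why: Addition of a lithium acetylide to a γ-lactone, which stops at the tetrahedral alkoxide until the cold acidic quench, converts C9 into an ynone and frees O12; the extra acetylide only deprotonates O2 and O14, which cannot reach C9 because they lie on the opposite ring face.

Step 11
Reactants: 15 C9 ynone triol
Product: 16 C12 tert-butyldimethylsilyl ether ynone diol
Conditions: TBSCl, imidazole, DMF, 0 °C
Reagents that add atoms: tert-butyldimethylsilyl chloride, CC(C)(C)[Si](C)(C)Cl
Why: Chemoselective silylation of the only primary hydroxyl, which also draws the hemiketal/hydroxy ketone equilibrium to the open ynone.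

Step 12
Reactants: 16 C12 silyl ether ynone diol
Product: 17 2,14-diacetate ynone
Conditions: Ac2O, pyridine, DMAP (cat.), CH2Cl2, 0 °C to rt
Reagents that add atoms: acetic anhydride, CC(=O)OC(C)=O
Why: DMAP-catalysed acetylation places the two acetates of the target while C9 is still a ketone, which is what later distinguishes O9 from O2 and O14; H10, flanked by two quaternary carbons, should not be exchanged by amine bases.

Step 13
Reactants: 17 2,14-diacetate ynone
Product: 18 (9R)-propargylic alcohol
Conditions: (R)-Me-CBS oxazaborolidine, catecholborane, CH2Cl2, −78 °C; pH 7 buffer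
Reagents that add atoms: none
Why: Corey–Bakshi–Shibata reduction of an ynone, with the slim alkynyl group as the small and the cyclopentyl group as the large substituent, sets 9R under reagent control and tolerates acetates, acetal and vinyl group when catecholborane is the hydride source.

Step 14
Reactants: 18 (9R)-propargylic alcohol
Product: 20 (7Z)-C8 alkenyl iodide (I cis to C6; C9 trans to C6; free O9H), via alkenylstannane 19 (not isolated)
Conditions: [Cp*RuCl]4 (2.5 mol %), Bu3SnH, CH2Cl2, rt; then I2, 0 °C
Reagents that add atoms: iodine, II; tributyltin hydride, CCCC[SnH](CCCC)CCCC (tin stays only in 19)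
Why: Hydroxyl-directed ruthenium-catalysed trans-hydrostannation puts tin on C8 (proximal to the free C9 hydroxyl) and hydrogen on C7 on opposite sides, and tin–iodine exchange with retention gives the Z iodide in which C9 is trans to C6.

Step 15
Reactants: 20 (7Z)-C8 alkenyl iodide; 21 tert-butyl 2-bromopropanoate
Product: 23 (7E)-tert-butyl ester acetal (C17–C19 arm on C8 cis to C6; C17 epimers), via Reformatsky reagent 22 (not isolated)
Conditions: 21, Zn dust (TMSCl-activated), THF, rt; then 20, Pd(dba)2 (5 mol %), QPhos (5 mol %), THF, rt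
Reagents that add atoms: zinc, [Zn] (stays only in 22)
Why: Negishi-type cross-coupling of a Reformatsky reagent with an alkenyl iodide proceeds with retention and installs C17–C19 cis to C6; oxidative addition to the C–I bond at room temperature with a bulky monophosphine should outrun ionisation of the neopentylic allylic acetate, and C17 forms as an epimer mixture that is settled in step 19.

Step 16
Reactants: 23 (7E)-tert-butyl ester acetal
Product: 24 (7E)-enal (C6 aldehyde; C17 epimers)
Conditions: PPTS, acetone/H2O 10:1, rt
Reagents that add atoms: water, O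
Why: Acid-catalysed hydrolysis of an allylic acetal is fast under conditions that leave silyl ether, tert-butyl ester and acetates intact, and the aldehyde, being trans to C9 across C7=C8, cannot form a lactol with O9.

Step 17
Reactants: 24 (7E)-enal; 25 ethyltriphenylphosphonium bromide
Product: 29 9-hydroxy (5Z,7E)-dienyl iodide tert-butyl ester (key-step precursor; C17 epimers), via ethylidene ylide 26 (not isolated), via iodoethylphosphonium iodide 27 (not isolated), via iodoethylidene ylide 28 (not isolated)
Conditions: 25, n-BuLi, THF, rt; I2, −78 °C; NaHMDS, −20 °C; 24, −78 to −20 °C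
Reagents that add atoms: iodine, II
Why: Stork–Zhao-type Wittig olefination with the non-stabilised α-iodo ylide gives, through the kinetically favoured cis-oxaphosphetane, the 5Z iodoalkene (iodine cis to C7); excess ylide covers the free hydroxyl and the low temperature protects the acidic H17 and the acetates.

Step 18
Reactants: 29 9-hydroxy (5Z,7E)-dienyl iodide tert-butyl ester
Product: 31 (7S,8R,9R)-8,9-dihydroxy γ-lactone with 5Z vinyl iodide (C17 epimers), via epoxy ester 30 (not isolated)
Conditions: VO(acac)2 (5 mol %), t-BuOOH (decane), CH2Cl2, 0 °C; then CSA (0.3 equiv), 0 °C to rt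
Reagents that add atoms: tert-butyl hydroperoxide, CC(C)(C)OO
Why: The vanadium(V) alkoxide of the C9 hydroxyl binds t-BuOOH and transfers oxygen only to the adjacent C7=C8 bond (hydroxyl-directed vanadium epoxidation), leaving untouched the vinyl group, whose allylic oxygen is acetylated, and the electron-poor iodoalkene. C8 is controlled by A1,2 strain: with C17 on the carbinol-bearing olefin carbon the reactive rotamer puts H9, not C10, next to C17, so oxygen arrives erythro to O9 (8R). Acid then activates the vinyl epoxide 30 and the ester carbonyl oxygen attacks C7 from the rear in a 5-endo-tet closure of the O7–C7–C8–C17–C19 ring, the alkoxycarbenium ion shedding isobutene; the closest known reactions are the lactonisation of β,γ-epoxy esters and the endo-selective acid-catalysed opening of vinyl epoxides by internal oxygen nucleophiles. C7 is controlled by the olefin geometry fixed in step 14: inversion at C7 and retention at C8 turn the E olefin (C6 cis to C17) into the lactone with C6 cis to the C8 hydroxyl (7S). Attack at C7 rather than 4-exo attack at C8 is secured by the allylic activation of C7 and the strain of a β-lactone, and SN2 character by the inductively deactivating iodine on C5 and the low temperature. The bulky tert-butyl ester keeps O9 from being acylated before the epoxide is opened.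

Step 19
Reactants: 31 8,9-dihydroxy γ-lactone
Product: 33 (17R)-8,9-acetonide lactone, via acetonide C17 epimers 32 (not isolated)
Conditions: 2-methoxypropene, PPTS (cat.), CH2Cl2, 0 °C to rt; then DBU, rt
Reagents that add atoms: 2-methoxypropene, COC(C)=C
Why: Acid-catalysed acetonide formation with an enol ether blocks O8 and O9 (no acyl shift to O9, no lactol later), after which DBU equilibrates C17 through the lactone enolate to the epimer with C18 anti to the bulky C9 branch and cis to O8, i.e. 17R.

Step 20
Reactants: 33 (17R)-8,9-acetonide lactone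
Product: 35 ten-membered carbocycle (5Z; C12 silyl ether; 8,9-acetonide; 2,14-diacetate), via B-alkyl borane 34 (not isolated)
Conditions: 9-BBN, THF, rt; then slow addition to Pd(dppf)Cl2·CH2Cl2, AsPh3, Cs2CO3, DMF/THF/H2O, 1 mM, 45 °C
Reagents that add atoms: 9-borabicyclo[3.3.1]nonane, [H]B1C2CCCC1CCC2 (boron stays only in 34)
Why: Hydroboration and intramolecular B-alkyl Suzuki–Miyaura coupling: 9-BBN adds only to the monosubstituted olefin with boron on C4, coupling at C5 occurs with retention so that the ring olefin is 5Z, and the dioxolane holds C7–C8–C9–C10 in a gauche turn that brings C4 and C5 together under high dilution.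

Step 21
Reactants: 35 ten-membered carbocycle
Product: 36 C12 primary alcohol
Conditions: HF·pyridine, pyridine, THF, 0 °C to rt
Reagents that add atoms: none
Why: Fluoride-mediated cleavage of the primary silyl ether under buffered conditions leaves acetates, lactone and acetonide untouched.

Step 22
Reactants: 36 C12 primary alcohol
Product: 37 C12 aldehyde 8,9-acetonide
Conditions: Dess–Martin periodinane, NaHCO3, CH2Cl2, 0 °C to rt
Reagents that add atoms: none
Why: Dess–Martin oxidation of the neopentyl primary alcohol gives the non-enolisable C12 aldehyde, and with O9 still masked no lactol can form and be over-oxidised.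

Step 23
Reactants: 37 C12 aldehyde 8,9-acetonide
Product: 38 CNP0123121.2 (target)
Conditions: AcOH/H2O 4:1, 40 °C
Reagents that add atoms: none
Why: Mild aqueous acid hydrolysis of the dioxolane frees the C8 and C9 hydroxyls without touching acetates, lactone, aldehyde or any stereocentre, giving the target.

Compound list
1 | but-2-yn-1-ol | CC#CCO | starting material
2 | 3-chloro-2-methylprop-1-ene | CC(=C)CCl | starting material
3 | but-2-ynyl methallyl ether | CC#CCOCC(C)=C | intermediate
4 | (3aS)-bicyclic enone | O=C1C[C@]2(C)COCC2=C1C | intermediate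
5 | cis-fused keto ether | O=C1C[C@]2(C)COC[C@@H]2[C@@H]1C | intermediate
6 | cis-fused keto lactone | O=C1C[C@]2(C)COC(=O)[C@@H]2[C@@H]1C | intermediate
7 | C14 trimethylsilyl enol ether | C[Si](C)(C)OC1=C(C)[C@H]2C(=O)OC[C@@]2(C)C1 | intermediate
8 | acrolein | C=CC=O | starting material
9 | aldol keto lactone (C2 epimers) | O=C1C[C@]2(C)COC(=O)[C@@H]2[C@@]1(C)C(O)C=C | intermediate
10 | (14S)-diol lactone (C2 epimers) | O[C@H]1C[C@]2(C)COC(=O)[C@@H]2[C@@]1(C)C(O)C=C | intermediate
11 | (14S)-hydroxy vinyl ketone lactone | O[C@H]1C[C@]2(C)COC(=O)[C@@H]2[C@@]1(C)C(=O)C=C | intermediate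
12 | (2R,14S)-syn-1,3-diol lactone | O[C@H]1C[C@]2(C)COC(=O)[C@@H]2[C@@]1(C)[C@H](O)C=C | intermediate
13 | 3,3-diethoxyprop-1-yne | C#CC(OCC)OCC | starting material
14 | lithium 3,3-diethoxyprop-1-yn-1-ide | [Li]C#CC(OCC)OCC | intermediate
15 | C9 ynone triol | O[C@H]1C[C@](C)(CO)[C@H](C(=O)C#CC(OCC)OCC)[C@@]1(C)[C@H](O)C=C | intermediate
16 | C12 silyl ether ynone diol | O[C@H]1C[C@](C)(CO[Si](C)(C)C(C)(C)C)[C@H](C(=O)C#CC(OCC)OCC)[C@@]1(C)[C@H](O)C=C | intermediate
17 | 2,14-diacetate ynone | CC(=O)O[C@H]1C[C@](C)(CO[Si](C)(C)C(C)(C)C)[C@H](C(=O)C#CC(OCC)OCC)[C@@]1(C)[C@H](OC(C)=O)C=C | intermediate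
18 | (9R)-propargylic alcohol | CC(=O)O[C@H]1C[C@](C)(CO[Si](C)(C)C(C)(C)C)[C@H]([C@@H](O)C#CC(OCC)OCC)[C@@]1(C)[C@H](OC(C)=O)C=C | intermediate
19 | (7Z)-C8 tributylstannane | CC(=O)O[C@H]1C[C@](C)(CO[Si](C)(C)C(C)(C)C)[C@H]([C@@H](O)/C(=C/C(OCC)OCC)[Sn](CCCC)(CCCC)CCCC)[C@@]1(C)[C@H](OC(C)=O)C=C | intermediate
20 | (7Z)-C8 alkenyl iodide | CC(=O)O[C@H]1C[C@](C)(CO[Si](C)(C)C(C)(C)C)[C@H]([C@@H](O)/C(I)=C/C(OCC)OCC)[C@@]1(C)[C@H](OC(C)=O)C=C | intermediate
21 | tert-butyl 2-bromopropanoate | CC(Br)C(=O)OC(C)(C)C | starting material
22 | (1-tert-butoxy-1-oxopropan-2-yl)zinc bromide | CC([Zn]Br)C(=O)OC(C)(C)C | intermediate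
23 | (7E)-tert-butyl ester acetal (C17 epimers) | CC(=O)O[C@H]1C[C@](C)(CO[Si](C)(C)C(C)(C)C)[C@H]([C@@H](O)/C(=C/C(OCC)OCC)C(C)C(=O)OC(C)(C)C)[C@@]1(C)[C@H](OC(C)=O)C=C | intermediate
24 | (7E)-enal (C17 epimers) | CC(=O)O[C@H]1C[C@](C)(CO[Si](C)(C)C(C)(C)C)[C@H]([C@@H](O)/C(=C/C=O)C(C)C(=O)OC(C)(C)C)[C@@]1(C)[C@H](OC(C)=O)C=C | intermediate
25 | ethyltriphenylphosphonium bromide | CC[P+](c1ccccc1)(c1ccccc1)c1ccccc1.[Br-] | starting material
26 | ethylidenetriphenylphosphorane | CC=P(c1ccccc1)(c1ccccc1)c1ccccc1 | intermediate
27 | (1-iodoethyl)triphenylphosphonium iodide | CC(I)[P+](c1ccccc1)(c1ccccc1)c1ccccc1.[I-] | intermediate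
28 | (1-iodoethylidene)triphenylphosphorane | CC(I)=P(c1ccccc1)(c1ccccc1)c1ccccc1 | intermediate
29 | 9-hydroxy (5Z,7E)-dienyl iodide tert-butyl ester, key-step precursor (C17 epimers) | CC(=O)O[C@H]1C[C@](C)(CO[Si](C)(C)C(C)(C)C)[C@H]([C@@H](O)/C(=C/C=C(/C)I)C(C)C(=O)OC(C)(C)C)[C@@]1(C)[C@H](OC(C)=O)C=C | intermediate
30 | erythro 7,8-epoxy ester (C17 epimers) | CC(=O)O[C@H]1C[C@](C)(CO[Si](C)(C)C(C)(C)C)[C@H]([C@@H](O)[C@]2(O[C@@H]2/C=C(/C)I)C(C)C(=O)OC(C)(C)C)[C@@]1(C)[C@H](OC(C)=O)C=C | intermediate
31 | (7S,8R,9R)-8,9-dihydroxy γ-lactone, key-step product (C17 epimers) | CC(=O)O[C@H]1C[C@](C)(CO[Si](C)(C)C(C)(C)C)[C@H]([C@@H](O)[C@@]2(O)[C@H](/C=C(/C)I)OC(=O)C2C)[C@@]1(C)[C@H](OC(C)=O)C=C | intermediate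
32 | 8,9-acetonide lactone (C17 epimers) | CC(=O)O[C@H]1C[C@](C)(CO[Si](C)(C)C(C)(C)C)[C@H]([C@H]2OC(C)(C)O[C@@]23[C@H](/C=C(/C)I)OC(=O)C3C)[C@@]1(C)[C@H](OC(C)=O)C=C | intermediate
33 | (17R)-8,9-acetonide lactone | CC(=O)O[C@H]1C[C@](C)(CO[Si](C)(C)C(C)(C)C)[C@H]([C@H]2OC(C)(C)O[C@@]23[C@H](/C=C(/C)I)OC(=O)[C@@H]3C)[C@@]1(C)[C@H](OC(C)=O)C=C | intermediate
34 | C4 B-alkyl-9-BBN | CC(=O)O[C@H]1C[C@](C)(CO[Si](C)(C)C(C)(C)C)[C@H]([C@H]2OC(C)(C)O[C@@]23[C@H](/C=C(/C)I)OC(=O)[C@@H]3C)[C@@]1(C)[C@H](OC(C)=O)CCB1C2CCCC1CCC2 | intermediate
35 | ten-membered carbocycle, C12 silyl ether | CC(=O)O[C@H]1C[C@](C)(CO[Si](C)(C)C(C)(C)C)[C@@H]2[C@H]4OC(C)(C)O[C@@]43[C@H](/C=C(/C)CC[C@@H](OC(C)=O)[C@@]12C)OC(=O)[C@@H]3C | intermediate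
36 | C12 primary alcohol | CC(=O)O[C@H]1C[C@](C)(CO)[C@@H]2[C@H]4OC(C)(C)O[C@@]43[C@H](/C=C(/C)CC[C@@H](OC(C)=O)[C@@]12C)OC(=O)[C@@H]3C | intermediate
37 | C12 aldehyde 8,9-acetonide | CC(=O)O[C@H]1C[C@](C)(C=O)[C@@H]2[C@H]4OC(C)(C)O[C@@]43[C@H](/C=C(/C)CC[C@@H](OC(C)=O)[C@@]12C)OC(=O)[C@@H]3C | intermediate
38 | CNP0123121.2 | CC(=O)O[C@H]1C[C@](C)(C=O)[C@@H]2[C@@H](O)[C@@]3(O)[C@H](/C=C(/C)CC[C@@H](OC(C)=O)[C@@]12C)OC(=O)[C@@H]3C | target

Total step count: 23
Longest linear sequence: 23 steps (from 1; compounds 2, 8, 13, 21 and 25 are bought)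

Steps most likely to fail

**Step 20 (ring closure at C4–C5).** Intermolecular coupling, protodeboronation or β-hydride elimination may outrun closure of the strained ten-membered ring, and the aqueous base may attack the esters.
- The fallback sets out from 33 and replaces the boron ate chemistry by a base-free organozinc closure.
- Hydroboration with 9-BBN followed by perborate oxidation gives the C4 primary alcohol F1.
- Appel iodination (I2, PPh3, imidazole) gives the C4 alkyl iodide F2.
- Zinc insertion (Zn, LiCl, THF) goes selectively into the sp3 C–I bond and gives the C4 alkylzinc iodide F3.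
- F3 is closed by intramolecular Negishi coupling (Pd(dppf)Cl2, high dilution) onto the vinyl iodide with retention, coming back to the route at 35.

**Step 18 (key step).** Three processes may go wrong: oxygen transfer may show poor facial selectivity, C7 may ionise before the C–O bond forms and lose its stereospecificity, or the acyl group may end on O9.
- The fallback sets out from 29 and changes both control elements.
- Epoxidation becomes reagent-controlled (Katsuki–Sharpless conditions: Ti(OiPr)4, D-(−)-DIPT, t-BuOOH, 4 Å sieves, −20 °C). This is the matched, erythro-selective pairing for a 9R carbinol, and 30 is now isolated.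
- The ring is then closed without Brønsted acid by stoichiometric Ti(OiPr)4. It chelates O9 and the epoxide oxygen and steers the internal carbonyl nucleophile to C7, the C3 position of the 2,3-epoxy alcohol (Caron–Sharpless type opening).
- The fallback comes back to the route at 31 and needs no compound outside the list.

**Step 2 (asymmetric Pauson–Khand).** The 1,1-disubstituted olefin binds rhodium poorly, so turnover and enantioselectivity may both be low.
- The fallback sets out from 3. A stoichiometric cobalt Pauson–Khand reaction (Co2(CO)8, then NMO) gives the racemic enone F4.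
- Reduction with (R)-Me-CBS/catecholborane converts the two enantiomers into the diastereomeric (11S,14S)-allylic alcohol F5 and (11R,14S)-allylic alcohol F6, which are separated by chromatography.
- MnO2 oxidation of F5 comes back to the route at enantiopure 4.

Further compounds
F1 | step 20 | C4 primary alcohol | CC(=O)O[C@H]1C[C@](C)(CO[Si](C)(C)C(C)(C)C)[C@H]([C@H]2OC(C)(C)O[C@@]23[C@H](/C=C(/C)I)OC(=O)[C@@H]3C)[C@@]1(C)[C@H](OC(C)=O)CCO
F2 | step 20 | C4 alkyl iodide | CC(=O)O[C@H]1C[C@](C)(CO[Si](C)(C)C(C)(C)C)[C@H]([C@H]2OC(C)(C)O[C@@]23[C@H](/C=C(/C)I)OC(=O)[C@@H]3C)[C@@]1(C)[C@H](OC(C)=O)CCI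
F3 | step 20 | C4 alkylzinc iodide | CC(=O)O[C@H]1C[C@](C)(CO[Si](C)(C)C(C)(C)C)[C@H]([C@H]2OC(C)(C)O[C@@]23[C@H](/C=C(/C)I)OC(=O)[C@@H]3C)[C@@]1(C)[C@H](OC(C)=O)CC[Zn]I
F0 | step 18 | none | none
F4 | step 2 | racemic enone | O=C1CC2(C)COCC2=C1C
F5 | step 2 | (11S,14S)-allylic alcohol | O[C@H]1C[C@]2(C)COCC2=C1C
F6 | step 2 | (11R,14S)-allylic alcohol | O[C@H]1C[C@@]2(C)COCC2=C1C
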